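Atom numbers are those of ring A, the only ring: C1 (C=O), C2=C3, C4H2, C5 (carbinol carbon bearing OH and nonadecyl), C6H2.
Enabling feature: the C5 hydroxyl is 1,3 to the C1 ketone and C2=C3 joins the acyl carbon C1 to the allylic C4, so ring A is the metathesis closure of an open-chain C5-allyl β-hydroxy enone, itself the mono-allylation product of a β-diketone (C1=O, C5=O).
Retrosynthesis: cut C2=C3 (ring-closing metathesis, C2 capped as a styryl group that leaves as styrene), then C4–C5 (allyl transfer to the C5 ketone), then C5–C6 (Claisen acylation).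
Forward: icosanoyl chloride and the enolate of (E)-4-phenylbut-3-en-2-one give the cinnamoyl β-diketone (C5–C6), a chiral allylchlorosilane adds allyl at C5 (C4–C5), and metathesis closes ring A last (C2=C3).
Stereochemistry: C5 (S), the only stereocenter, is set in the allyl transfer by the (S,S)-diamine on silicon through a temporary six-membered O1–Si–O5 ring that is hydrolysed on work-up; the last step is neutral and leaves C5 untouched.
Helpers: the styryl cap (directs silylation to O1 and allyl transfer to C5, keeps the enone stable, is expelled in the ring closure) and the silicon tether; no protecting group is used.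

Key step: step 3

Assumption: the (S,S)-configured allylchlorosilane used in step 2 is taken to deliver allyl to the face of the C5 ketone that gives the (S)-carbinol; if the sense of induction is the opposite, the (R,R)-enantiomer of the reagent is used with no other change.

Step 1
Reactants: 1 icosanoyl chloride; 2 (E)-4-phenylbut-3-en-2-one
Product: 4 (E)-1-phenyltetracos-1-ene-3,5-dione, via lithium dienolate 3 (not isolated)
Conditions: LiN(SiMe3)2 (2.1 equiv), 2 (2.1 equiv), THF, −78 °C; 1 (1.0 equiv), −78 to 0 °C; 1 M HCl
Reagents that add atoms: none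
Why: Crossed Claisen condensation by C-acylation of a preformed lithium enolate: 2 has a single enolisable position, so LiN(SiMe3)2 should give only the cross-conjugated enolate 3, which is acylated by 1, while the second equivalent of 3 deprotonates the acidic β-diketone as it forms and so shields it from a second acylation; no stereocenter is created.

Step 2
Reactants: 4 (E)-1-phenyltetracos-1-ene-3,5-dione; 5 (3aS,7aS)-2-allyl-1,3-bis(4-bromobenzyl)-2-chlorooctahydro-1H-1,3,2-benzodiazasilole
Product: 8 (1E,5S)-5-hydroxy-1-phenyl-5-(prop-2-en-1-yl)tetracos-1-en-3-one, via silyl dienol ether hydrochloride 6 (not isolated), via spiro dioxasiline hydrochloride 7 (not isolated)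
Conditions: 5 (1.3 equiv), CHCl3, 23 °C; then 1 M HCl, EtOAc, 0 °C
Reagents that add atoms: none
Why: Enantioselective allylation of a β-diketone with a chiral diamine-derived allylchlorosilane: the enol of 4 should displace chloride on silicon at O1 (6, the styryl-conjugated dienol ether), the HCl so formed stays on a ring nitrogen and makes silicon strongly Lewis acidic, and the non-conjugated C5 ketone, held in a six-membered O1–Si–O5 chelate, should receive the allyl group through a closed chair-like transition state whose face is dictated by the (S,S)-diamine backbone, giving the (S)-carbinol in 7 and, after hydrolysis of the Si–O bonds, 8.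

Step 3
Reactants: 8 (1E,5S)-5-hydroxy-1-phenyl-5-(prop-2-en-1-yl)tetracos-1-en-3-one
Product: 9 (S)-5-hydroxy-5-nonadecylcyclohex-2-en-1-one
Conditions: second-generation Grubbs catalyst (H2IMes)(PCy3)Cl2Ru=CHPh (5 mol %), 1,4-benzoquinone (10 mol %), CH2Cl2 (0.005 M), 40 °C
Reagents that add atoms: none
Why: Ring-closing olefin metathesis through ruthenacyclobutanes: the benzylidene (H2IMes)Cl2Ru=CHPh should first exchange with the unhindered allyl alkene of 8 (styrene leaves), and the alkylidene now on C3 should add across the C2=CHPh bond of the enone in an intramolecular [2+2] step whose cycloreversion forms C2=C3 and returns the same benzylidene, so the styryl cap is expelled as the catalyst's own carbene and no ethylene is produced. The closest known reaction type is the ring-closing metathesis of 1,7-dienes in which one alkene belongs to a cinnamoyl or crotonoyl ketone or ester, which gives cyclohex-2-enones and 5,6-dihydropyran-2-ones. Ring A closes as the six-membered ring of a 1,7-diene with the new double bond endocyclic and necessarily cis; no other ring size is available because 8 holds only these two alkenes. No stereocenter is formed, and C5 is kept because the medium is neutral and aprotic, which shuts off the retro-aldol and β-elimination paths of this tertiary β-hydroxy ketone. The step needs cyclisation to win over intermolecular metathesis and over oxa-Michael addition of the C5 hydroxyl to the enone: the conjugated, 1,2-disubstituted styryl alkene does not homodimerise, the geminal substitution at C5 folds the chain, high dilution favours the ring, and 1,4-benzoquinone intercepts Ru–H species that could isomerise the allyl group or the product.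

Compound list
1 | icosanoyl chloride | CCCCCCCCCCCCCCCCCCCC(=O)Cl | starting material
2 | (E)-4-phenylbut-3-en-2-one | CC(=O)/C=C/c1ccccc1 | starting material
3 | lithium (3E)-4-phenylbuta-1,3-dien-2-olate | [Li+].[O-]C(=C)/C=C/c1ccccc1 | intermediate
4 | (E)-1-phenyltetracos-1-ene-3,5-dione (drawn as the diketo tautomer, largely enolised) | CCCCCCCCCCCCCCCCCCCC(=O)CC(=O)/C=C/c1ccccc1 | intermediate
5 | (3aS,7aS)-2-allyl-1,3-bis(4-bromobenzyl)-2-chlorooctahydro-1H-1,3,2-benzodiazasilole | C=CC[Si]1(Cl)N(Cc2ccc(Br)cc2)[C@H]3CCCC[C@@H]3N1Cc1ccc(Br)cc1 | starting material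
6 | silyl dienol ether of 4: (3aS,7aS)-2-allyl-1,3-bis(4-bromobenzyl)-2-{[(1E,3Z)-5-oxo-1-phenyltetracosa-1,3-dien-3-yl]oxy}octahydro-1H-1,3,2-benzodiazasilole, as its hydrochloride | CCCCCCCCCCCCCCCCCCCC(=O)/C=C(/C=C/c1ccccc1)O[Si]1(CC=C)N(Cc2ccc(Br)cc2)[C@H]3CCCC[C@@H]3N1Cc1ccc(Br)cc1.Cl | intermediate
7 | spirocyclic silyl ether after allyl transfer: 4H-1,3,2-dioxasiline ring (O1–Si–O5–C5–C6=C1) with nonadecyl and allyl on the (S)-configured C5 and (E)-styryl on C1, spiro at silicon to the (S,S)-N,N'-bis(4-bromobenzyl)cyclohexane-1,2-diamine ring, as its hydrochloride | CCCCCCCCCCCCCCCCCCC[C@]1(CC=C)C=C(/C=C/c2ccccc2)O[Si]3(O1)N(Cc4ccc(Br)cc4)[C@H]5CCCC[C@@H]5N3Cc3ccc(Br)cc3.Cl | intermediate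
8 | (1E,5S)-5-hydroxy-1-phenyl-5-(prop-2-en-1-yl)tetracos-1-en-3-one | CCCCCCCCCCCCCCCCCCC[C@](O)(CC=C)CC(=O)/C=C/c1ccccc1 | intermediate
9 | (S)-5-hydroxy-5-nonadecylcyclohex-2-en-1-one | CCCCCCCCCCCCCCCCCCC[C@]1(O)CC=CC(=O)C1 | target

Total step count: 3. Longest linear sequence: 3 steps (1 to 4 to 8 to 9).

Steps most likely to fail

1. Step 2. The allyl group may be delivered to the conjugated C1 carbonyl instead of C5, or with poor facial discrimination at a ketone flanked by two methylene groups. The fallback sets out from 1 and comes back at 8. Acylation of allyltrimethylsilane with 1 (AlCl3, CH2Cl2, −78 °C; Hosomi–Sakurai acylation) would give tricos-1-en-4-one F1. Aldol addition of enolate 3 to F1, after transmetalation with CeCl3 to suppress enolisation of the β,γ-unsaturated ketone, would give racemic (1E)-5-hydroxy-1-phenyl-5-(prop-2-en-1-yl)tetracos-1-en-3-one F2 with the connectivity fixed by construction. Preparative chromatography on a chiral stationary phase would then deliver 8 and set aside (1E,5R)-5-hydroxy-1-phenyl-5-(prop-2-en-1-yl)tetracos-1-en-3-one F3.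

2. Step 3. Turnover at the electron-poor, phenyl-substituted enone alkene may be slow, so that oligomerisation through the allyl groups or dehydration of the product to the phenol on long heating takes over. The fallback sets out from 8 and comes back at 9. Luche reduction of 8 (NaBH4, CeCl3·7H2O, MeOH, −78 °C) would give (1E,5S)-1-phenyl-5-(prop-2-en-1-yl)tetracos-1-ene-3,5-diol F4 as both C3 epimers. Its styrene-type alkene is no longer conjugated to a carbonyl and should close with the same catalyst to (5S)-5-nonadecylcyclohex-2-ene-1,5-diol F5. MnO2 (CH2Cl2, 23 °C) would then oxidise only the secondary allylic hydroxyl and give 9.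

3. Step 1. O-acylation of the enolate or a second C-acylation of the product may erode the conversion to the diketone. The fallback sets out from 1 and comes back at 4. C-acylation of acetylacetone with 1 (MgCl2, pyridine, CH2Cl2) would give 3-acetyltricosane-2,4-dione F6, and retro-Claisen deacetylation (NaOMe, MeOH) would give tricosane-2,4-dione F7. A boron-templated aldol condensation of the terminal methyl group of F7 with benzaldehyde (B2O3, B(OBu)3, n-BuNH2, EtOAc; then dilute HCl) would build the styryl unit and give 4.

Further compounds
F1 | step 2 | tricos-1-en-4-one | CCCCCCCCCCCCCCCCCCCC(=O)CC=C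
F2 | step 2 | racemic (1E)-5-hydroxy-1-phenyl-5-(prop-2-en-1-yl)tetracos-1-en-3-one | CCCCCCCCCCCCCCCCCCCC(O)(CC=C)CC(=O)/C=C/c1ccccc1
F3 | step 2 | (1E,5R)-5-hydroxy-1-phenyl-5-(prop-2-en-1-yl)tetracos-1-en-3-one | CCCCCCCCCCCCCCCCCCC[C@@](O)(CC=C)CC(=O)/C=C/c1ccccc1
F4 | step 3 | (1E,5S)-1-phenyl-5-(prop-2-en-1-yl)tetracos-1-ene-3,5-diol, both C3 epimers | CCCCCCCCCCCCCCCCCCC[C@](O)(CC=C)CC(O)/C=C/c1ccccc1
F5 | step 3 | (5S)-5-nonadecylcyclohex-2-ene-1,5-diol, both C1 epimers | CCCCCCCCCCCCCCCCCCC[C@]1(O)CC=CC(O)C1
F6 | step 1 | 3-acetyltricosane-2,4-dione | CCCCCCCCCCCCCCCCCCCC(=O)C(C(C)=O)C(C)=O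
F7 | step 1 | tricosane-2,4-dione | CCCCCCCCCCCCCCCCCCCC(=O)CC(C)=O
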